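All constants were chosen freely.

Slowness sits in one place in this flask: the first product waits to be captured or to decay, and I reckoned that wait.

substrate 0.010 M; partner 1.10 equiv; capture agent 3.00 mM; time 40 min

    substrate + partner → first product (k1 = 1.12 /M/s)
    partner + first product → bis adduct (k2 = 0.310 /M/s)
    2 partner → self-condensation product (k3 = 3.53 /M/s)
    first product + capture agent → trapped intermediate (k4 = 1.80 /M/s)
    first product → decomposed reagent (k5 = 0.00121 /s)

1. the state of affairs at 40 min: stopped, and by what, or still going (it is still moving / all of the substrate has reacted / forward and back rates have come level / the partner has run out first)
2. how much trapped intermediate there is at 40 min, in percent of the substrate charged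

- for a step with 2 of a species take k times the square, and two of it per event
- the reaction counts as stopped when no species that holds the substrate changes by six tenths of a point or more over the second half of the time
- run time (flask): 40 min

Partner halves by self-condensation in 0.215 min, shorter than the 3.4 min first product needs to meet it, so I dropped bis adduct and took partner as limiting reagent. With n, twice the self-condensation constant over the substrate constant, minus one, here 5.30, dividing partner's rates leaves substrate at one plus n times the equivalents, raised to minus one over n: 69.6%. So 3.04 mM of first product forms.

First product then chooses between capture and decay, whose half-lives as charged are 2.1 min and 9.5 min; capture slows as capture agent is used, so these two hold at the start. Their ratio is the charge C of capture agent over K, the level concentration at which capture and decay run equal, 0.672 mM. Dividing the rates gives decomposed reagent as K ln(C/E), with E the capture agent at the end. Trying E = K, the balance returned 0.966 mM; the mean, 0.819 mM, gave 21.8% trapped. I called the flask stopped by partner.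

The forecast said it is still moving and 19.5%, adding “this is a close call”. The simulation gave the partner has run out first, with partner at 0%, and 20.9%.

First product stood at 0.573% at 20.0 min and 0.0183% at 40.0 min, a fall of 0.55 percentage points, inside the margin for stopped. With 30% of capture agent left, K ln(C/E) gives 7.98% decomposed reagent in this flask, and the table holds 7.98%. The neighbour flask with 0.0018 M of capture agent kept 14% of its charge, so the same K gives 13.0%; that flask holds 13.0% decomposed reagent and 15.4% trapped intermediate.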